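**Retrosynthetic overview**

1. Target 23 ⇒ 22: the ten-membered carbocycle is closed last, by ring-closing metathesis across C1=C10; the acrolein unit of 22 comes from α-methylenation of aldehyde 21.
2. 21 ⇒ 12 + 18: the cis-fused α-methylene lactone (C6–C7 bond and C6–O–C12) is made first, by allylboration–lactonisation of enal 18 with allylboronate 12.
3. 12 ⇒ 4 + 6 + 9: C8 and its isovalerate are set on achiral aldehyde 4 by an amine-catalysed α-acyloxylation, trapped in the same flask by a borylmethyl ylide.
4. 18 ⇒ 13 (hydroalumination–iodination, Negishi coupling, oxidation); 4 ⇒ cyclopentene 1.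
5. Ring order: lactone (step 8), then carbocycle (step 10).

Assumption: C1–C15 are germacrane locants of the target (C6 lactone carbinol, C7 ring-fusion CH, C8 ester carbinol, C14 formyl carbon, C15 hydroxymethyl carbon), and only species that accumulate in the flask before the next reagent is added are numbered as non-isolated intermediates.

**Route**

Step 1
Reactants: 1 cyclopentene
Product: 4 5,5-dimethoxypentanal, via 5-hydroperoxy-5-methoxypentanal 2 (not isolated), via 5-hydroperoxy-1,1,5-trimethoxypentane 3 (not isolated)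
Conditions: O3, CH2Cl2/MeOH 5:1, −78 °C; TsOH·H2O, rt; NaHCO3; Me2S, rt
Reagents that add atoms: ozone [O-][O+]=O; methanol CO
Why: Ozonolysis with unsymmetrical work-up: methanol traps the carbonyl oxide as a methoxy hydroperoxide, acid acetalises only the free aldehyde terminus, and dimethyl sulfide then reduces the hydroperoxide terminus to the aldehyde, so the two ends of the C5 chain emerge differentiated.

Step 2
Reactants: 5 3-methylbutanoic anhydride (isovaleric anhydride)
Product: 6 bis(3-methylbutanoyl) peroxide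
Conditions: 5 (2.0 equiv), 30% aq H2O2 (1.0 equiv), 2 M NaOH (2.0 equiv), Et2O, 0 °C; organic layer washed with cold aq NaHCO3, dried (MgSO4), kept as a titrated 0.5 M solution, never concentrated
Reagents that add atoms: hydrogen peroxide OO
Why: Hydroperoxide anion opens one anhydride to the percarboxylate, which is acylated by a second anhydride (Schotten–Baumann-type acylation of hydrogen peroxide, the classical preparation of primary dialkanoyl peroxides), the other acyl group of each anhydride leaving as sodium 3-methylbutanoate in the aqueous layer.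

Step 3
Reactants: 7 methyl (triphenylphosphoranylidene)acetate; 8 2-(iodomethyl)-4,4,5,5-tetramethyl-1,3,2-dioxaborolane
Product: 9 [1-methoxy-1-oxo-3-(4,4,5,5-tetramethyl-1,3,2-dioxaborolan-2-yl)propan-2-yl]triphenylphosphonium iodide
Conditions: PhMe, 60 °C, 16 h; precipitate filtered
Reagents that add atoms: none
Why: Bestmann-type C-alkylation of an ester-stabilised ylide by a primary iodide, the operation used for the analogous silylmethyl reagent, here assisted by ate-complex formation at boron and 1,2-shift with loss of iodide; the salt precipitates, so alkylation stops at this stage.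

Step 4
Reactants: 4 5,5-dimethoxypentanal; 6 bis(3-methylbutanoyl) peroxide; 9 the phosphonium iodide
Product: 12 methyl (2E,4R)-7,7-dimethoxy-4-[(3-methylbutanoyl)oxy]-2-[(4,4,5,5-tetramethyl-1,3,2-dioxaborolan-2-yl)methyl]hept-2-enoate, via boron ylide 10 (not isolated), via acyloxy aldehyde 11 (not isolated)
Conditions: flask A: 9 (2.2 equiv), NaN(SiMe3)2 (2.15 equiv), THF, −78 → 0 °C; flask B: 4, 6 (1.05 equiv), (R)-2-(triphenylmethyl)pyrrolidine (10 mol%), hydroquinone (10 mol%), THF, 0 °C, 4 h; then A into B, 0 °C → rt, 12 h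
Reagents that add atoms: none
Why: Proposed new method: the E-enamine of 4 with the bulky (R)-pyrrolidine attacks the weak O–O bond of the dialkanoyl peroxide 6 at oxygen from its unshielded face (a displacement at O that releases isovalerate), giving (R)-11 just as benzoyl peroxide does in the known enamine-catalysed α-benzoyloxylation of aldehydes; 11 is then captured before it can epimerise by ester-stabilised ylide 10, the boron counterpart of the known silylmethyl ylide, in an E-selective Wittig olefination that places C8 cis to CH2B. The closest known reaction types are organocatalytic α-benzoyloxylation with in-flask Wittig trapping and Wittig reactions of α-(silylmethyl) ester ylides.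

Step 5
Reactants: 13 4-[(tert-butyldimethylsilyl)oxy]but-2-yn-1-ol
Product: 15 (2Z)-4-[(tert-butyldimethylsilyl)oxy]-3-iodobut-2-en-1-ol, via cyclic vinylalanate 14 (not isolated)
Conditions: NaAlH2(OCH2CH2OMe)2 (Red-Al, 1.5 equiv), THF, 0 °C; then I2, −78 → 0 °C; aq KNaC4H4O6 work-up
Reagents that add atoms: iodine II
Why: Hydroxyl-directed trans-hydroalumination of the propargylic alcohol delivers hydride to C5 and aluminium to C4 through a five-membered oxa-aluminacycle, and iododealumination with retention gives the Z-iodide with C6 cis to the carbon that will carry C3.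

Step 6
Reactants: 15 the Z-iodide; 16 but-3-en-1-ylzinc bromide (CH2=CHCH2CH2ZnBr)
Product: 17 (2E)-3-{[(tert-butyldimethylsilyl)oxy]methyl}hepta-2,6-dien-1-ol
Conditions: 16 (2.5 equiv, 0.5 M in THF), PdCl2(dppf) (5 mol%; dppf = 1,1'-bis(diphenylphosphino)ferrocene), THF, 50 °C
Reagents that add atoms: none
Why: Negishi sp2–sp3 cross-coupling proceeds with retention of alkene geometry, so the butenyl chain (C3) ends cis to C6 and C15 trans to C6, the C4=C5 geometry of the target.

Step 7
Reactants: 17 the dienol
Product: 18 (2E)-3-{[(tert-butyldimethylsilyl)oxy]methyl}hepta-2,6-dienal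
Conditions: MnO2 (15 equiv), CH2Cl2, rt
Reagents that add atoms: none
Why: Allylic oxidation with MnO2 is unambiguous because the only free hydroxyl is the C6 allylic alcohol, the C15 oxygen being silylated.

Step 8
Reactants: 12 the allylboronate; 18 the enal
Product: 21 (1R)-1-[(2R,3S)-2-[(1E)-2-(hydroxymethyl)hexa-1,5-dien-1-yl]-4-methylidene-5-oxooxolan-3-yl]-4-oxobutyl 3-methylbutanoate, via borate adduct 19 (not isolated), via silyl acetal lactone 20 (not isolated)
Conditions: 12 (1.2 equiv), PhMe (1 M), 80 °C, 48 h; then THF, 1 M aq HCl, rt, 6 h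
Reagents that add atoms: water O
Why: Thermal carbonyl allylboration through a closed six-membered chair followed by lactonisation: the C8 substituent, cis to CH2B, sits axial so C6 and C7 form syn (cis-lactone), and with C8–H held in the alkene plane by A(1,3) strain the aldehyde adds to the C7 face anti to the C8–O bond, translating (8R) into (6R,7S); aqueous HCl then hydrolyses the borate, completes lactone closure and removes acetal and silyl ether.

Step 9
Reactants: 21 the hydroxy aldehyde lactone
Product: 22 (1R)-1-[(2R,3S)-2-[(1E)-2-(hydroxymethyl)hexa-1,5-dien-1-yl]-4-methylidene-5-oxooxolan-3-yl]-3-formylbut-3-en-1-yl 3-methylbutanoate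
Conditions: 37% aq CH2O (1.5 equiv), pyrrolidine (20 mol%), propionic acid (20 mol%), i-PrOH, 45 °C
Reagents that add atoms: formaldehyde C=O
Why: Amine-catalysed Mannich condensation–elimination with formaldehyde (organocatalytic α-methylenation of aldehydes) acts on the only enolisable aldehyde and leaves the three stereocentres untouched.

Step 10
Reactants: 22 the 2-substituted acrolein
Product: 23 (3aS,4R,6E,10E,11aR)-6-formyl-10-(hydroxymethyl)-3-methylidene-2-oxo-2,3,3a,4,5,8,9,11a-octahydrocyclodeca[b]furan-4-yl 3-methylbutanoate (target)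
Conditions: second-generation Hoveyda–Grubbs catalyst RuCl2(H2IMes)(=CH–C6H4-2-OiPr) (10 mol%), 1,4-benzoquinone (20 mol%), ClCH2CH2Cl (1 mM), 60 °C, Ar sparge
Reagents that add atoms: none
Why: Ring-closing metathesis between the terminal vinyl group and the 2-substituted acrolein closes the ten-membered ring with loss of ethene; the conjugated E-enal (C2 trans to CHO) is also the ring-cis alkene, so conjugation and ring size favour the same isomer, while closure onto the lactone methylene would give a bridgehead alkene and the trisubstituted C4=C5 bond is inert.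

**Compound list**

1 | cyclopentene | C1=CCCC1 | starting material
2 | 5-hydroperoxy-5-methoxypentanal | O=CCCCC(OC)OO | intermediate
3 | 5-hydroperoxy-1,1,5-trimethoxypentane | COC(OC)CCCC(OC)OO | intermediate
4 | 5,5-dimethoxypentanal | O=CCCCC(OC)OC | intermediate
5 | 3-methylbutanoic anhydride (isovaleric anhydride) | CC(C)CC(=O)OC(=O)CC(C)C | starting material
6 | bis(3-methylbutanoyl) peroxide | CC(C)CC(=O)OOC(=O)CC(C)C | intermediate
7 | methyl (triphenylphosphoranylidene)acetate | COC(=O)C=P(c1ccccc1)(c1ccccc1)c1ccccc1 | starting material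
8 | 2-(iodomethyl)-4,4,5,5-tetramethyl-1,3,2-dioxaborolane | ICB1OC(C)(C)C(C)(C)O1 | starting material
9 | [1-methoxy-1-oxo-3-(pinacolboryl)propan-2-yl]triphenylphosphonium iodide | COC(=O)C(CB1OC(C)(C)C(C)(C)O1)[P+](c1ccccc1)(c1ccccc1)c1ccccc1.[I-] | intermediate
10 | methyl 3-(pinacolboryl)-2-(triphenylphosphoranylidene)propanoate (boron ylide) | COC(=O)C(CB1OC(C)(C)C(C)(C)O1)=P(c1ccccc1)(c1ccccc1)c1ccccc1 | intermediate
11 | (2R)-5,5-dimethoxy-1-oxopentan-2-yl 3-methylbutanoate | O=C[C@H](OC(=O)CC(C)C)CCC(OC)OC | intermediate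
12 | methyl (2E,4R)-7,7-dimethoxy-4-[(3-methylbutanoyl)oxy]-2-[(pinacolboryl)methyl]hept-2-enoate | COC(=O)/C(CB1OC(C)(C)C(C)(C)O1)=C/[C@H](OC(=O)CC(C)C)CCC(OC)OC | intermediate
13 | 4-[(tert-butyldimethylsilyl)oxy]but-2-yn-1-ol | OCC#CCO[Si](C)(C)C(C)(C)C | starting material
14 | sodium salt of the five-membered oxa-aluminacycle (O–Al–C4=C5–C6) carrying two 2-methoxyethoxy groups on Al and CH2OTBS on C4 | [Na+].COCCO[Al-]1(OCCOC)OCC=C1CO[Si](C)(C)C(C)(C)C | intermediate
15 | (2Z)-4-[(tert-butyldimethylsilyl)oxy]-3-iodobut-2-en-1-ol | OC/C=C(\I)CO[Si](C)(C)C(C)(C)C | intermediate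
16 | but-3-en-1-ylzinc bromide | C=CCC[Zn]Br | starting material
17 | (2E)-3-{[(tert-butyldimethylsilyl)oxy]methyl}hepta-2,6-dien-1-ol | OC/C=C(/CO[Si](C)(C)C(C)(C)C)CCC=C | intermediate
18 | (2E)-3-{[(tert-butyldimethylsilyl)oxy]methyl}hepta-2,6-dienal | O=C/C=C(/CO[Si](C)(C)C(C)(C)C)CCC=C | intermediate
19 | pinacol borate of the syn homoallylic alcohol (C6–O–Bpin, methyl ester not yet closed; same spatial arrangement at C6, C7, C8 as 20) | COC(=O)C(=C)[C@H]([C@H](OB1OC(C)(C)C(C)(C)O1)/C=C(/CO[Si](C)(C)C(C)(C)C)CCC=C)[C@H](OC(=O)CC(C)C)CCC(OC)OC | intermediate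
20 | (1R)-1-[(2R,3S)-2-[(1E)-2-{[(tert-butyldimethylsilyl)oxy]methyl}hexa-1,5-dien-1-yl]-4-methylidene-5-oxooxolan-3-yl]-4,4-dimethoxybutyl 3-methylbutanoate | C=C1C(=O)O[C@H](/C=C(/CO[Si](C)(C)C(C)(C)C)CCC=C)[C@@H]1[C@H](OC(=O)CC(C)C)CCC(OC)OC | intermediate
21 | (1R)-1-[(2R,3S)-2-[(1E)-2-(hydroxymethyl)hexa-1,5-dien-1-yl]-4-methylidene-5-oxooxolan-3-yl]-4-oxobutyl 3-methylbutanoate | C=C1C(=O)O[C@H](/C=C(/CO)CCC=C)[C@@H]1[C@H](OC(=O)CC(C)C)CCC=O | intermediate
22 | (1R)-1-[(2R,3S)-2-[(1E)-2-(hydroxymethyl)hexa-1,5-dien-1-yl]-4-methylidene-5-oxooxolan-3-yl]-3-formylbut-3-en-1-yl 3-methylbutanoate | C=C1C(=O)O[C@H](/C=C(/CO)CCC=C)[C@@H]1[C@H](OC(=O)CC(C)C)CC(=C)C=O | intermediate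
23 | (3aS,4R,6E,10E,11aR)-6-formyl-10-(hydroxymethyl)-3-methylidene-2-oxo-2,3,3a,4,5,8,9,11a-octahydrocyclodeca[b]furan-4-yl 3-methylbutanoate | C=C1C(=O)O[C@@H]2/C=C(/CO)CC/C=C(/C=O)C[C@@H](OC(=O)CC(C)C)[C@H]12 | target

**Step count and risks**

Total: 10 steps. Longest linear sequence: 6 steps (5, 6, 7, 8, 9, 10); the other branches (1, 4, 8, 9, 10; 2, 4, 8, 9, 10; and 3, 4, 8, 9, 10) are 5 steps each.

The three steps most likely to fail:

Step 4 (the proposed new step). The risks are single-electron transfer from the enamine to the aliphatic peroxide with decarboxylation, N-acylation of the catalyst, and an untested borylmethyl ylide. The fallback uses known chemistry only, sets out from 4 and comes back at 20. Amine-catalysed α-chlorination of 4 (N-chlorosuccinimide, 2,5-diphenylpyrrolidine of the hand that gives the S chloride) gives (2S)-2-chloro-5,5-dimethoxypentanal F1. NaBH4 in the same flask gives (2S)-2-chloro-5,5-dimethoxypentan-1-ol F2, and KOH closes (2R)-2-(3,3-dimethoxypropyl)oxirane F3 with inversion at C8. Dimethylsulfonium methylide (Me3SI, n-BuLi) opens the epoxide at its CH2 and eliminates to (3R)-6,6-dimethoxyhex-1-en-3-ol F4. Acylation with anhydride 5 (pyridine, 4-(dimethylamino)pyridine) gives (3R)-6,6-dimethoxyhex-1-en-3-yl 3-methylbutanoate F5. Ozonolysis (O3, then Me2S) gives aldehyde 11, which is taken at once into a Morita–Baylis–Hillman reaction with methyl acrylate (DABCO) to give, as a mixture of carbinol epimers, methyl (4R)-3-hydroxy-7,7-dimethoxy-2-methylidene-4-[(3-methylbutanoyl)oxy]heptanoate F6. N-Bromosuccinimide/Me2S converts it with allylic transposition into methyl (2Z,4R)-2-(bromomethyl)-7,7-dimethoxy-4-[(3-methylbutanoyl)oxy]hept-2-enoate F7. Indium-mediated Barbier allylation of enal 18 with this bromide (In powder, THF/H2O), which is syn-selective for such Z-bromides, and lactonisation (PPTS) return to 20; the acid treatment of step 8 then gives 21.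

Step 8. The risks are the sense or level of 1,2-induction from C8, a slow thermal addition to a β,β-disubstituted enal, and acyl migration from O8 to O6 leading to the isomeric lactone closed on O8. The fallback sets out from 12 and 18 and comes back at 20. It replaces substrate control by catalyst control: the same partners are combined at −30 °C in PhMe with 10 mol% of a BINOL-derived phosphoric acid carrying 3,3'-bis(2,4,6-triisopropylphenyl) groups (or its N-triflyl phosphoramide), using the enantiomer found to be matched. The catalyst then chooses the aldehyde face, and because the chair couples the faces of C6 and C7, both centres follow; heating is avoided, which also suppresses acyl migration. This fallback makes no new compound (none F0).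

Step 10. The risks are oligomerisation through the terminal alkene, poor turnover on the electron-poor acrolein, and strain in the cis,cis-cyclodecadiene. The fallback sets out from 20 (step 8 worked up without acid) and comes back at 23. It moves the ring closure to the allylic-alcohol oxidation level with C15 still silylated. Selective acetal hydrolysis (Amberlyst-15, wet acetone) gives the 4-oxobutyl ester with the silyl ether retained F8. α-Methylenation as in step 9 gives the silylated 3-formylbut-3-enyl ester F9. Luche reduction (NaBH4, CeCl3·7H2O, MeOH, −78 °C) gives the 2-(hydroxymethyl)allyl compound F10. Hydroxyl-assisted ring-closing metathesis of this electron-neutral 1,1-disubstituted alkene gives the 14-hydroxy 15-O-silyl macrocycle F11. MnO2, which now finds only the C14 allylic alcohol, gives the 15-O-silyl ether of the target F12, and HF·pyridine returns to 23.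

**Further compounds**

F1 | step 4 | (2S)-2-chloro-5,5-dimethoxypentanal | O=C[C@@H](Cl)CCC(OC)OC
F2 | step 4 | (2S)-2-chloro-5,5-dimethoxypentan-1-ol | OC[C@@H](Cl)CCC(OC)OC
F3 | step 4 | (2R)-2-(3,3-dimethoxypropyl)oxirane | COC(OC)CC[C@@H]1CO1
F4 | step 4 | (3R)-6,6-dimethoxyhex-1-en-3-ol | C=C[C@H](O)CCC(OC)OC
F5 | step 4 | (3R)-6,6-dimethoxyhex-1-en-3-yl 3-methylbutanoate | C=C[C@H](OC(=O)CC(C)C)CCC(OC)OC
F6 | step 4 | methyl (4R)-3-hydroxy-7,7-dimethoxy-2-methylidene-4-[(3-methylbutanoyl)oxy]heptanoate (both C3 epimers) | COC(=O)C(=C)C(O)[C@H](OC(=O)CC(C)C)CCC(OC)OC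
F7 | step 4 | methyl (2Z,4R)-2-(bromomethyl)-7,7-dimethoxy-4-[(3-methylbutanoyl)oxy]hept-2-enoate | COC(=O)/C(CBr)=C/[C@H](OC(=O)CC(C)C)CCC(OC)OC
F0 | step 8 | none | none
F8 | step 10 | (1R)-1-[(2R,3S)-2-[(1E)-2-{[(tert-butyldimethylsilyl)oxy]methyl}hexa-1,5-dien-1-yl]-4-methylidene-5-oxooxolan-3-yl]-4-oxobutyl 3-methylbutanoate | C=C1C(=O)O[C@H](/C=C(/CO[Si](C)(C)C(C)(C)C)CCC=C)[C@@H]1[C@H](OC(=O)CC(C)C)CCC=O
F9 | step 10 | (1R)-1-[(2R,3S)-2-[(1E)-2-{[(tert-butyldimethylsilyl)oxy]methyl}hexa-1,5-dien-1-yl]-4-methylidene-5-oxooxolan-3-yl]-3-formylbut-3-en-1-yl 3-methylbutanoate | C=C1C(=O)O[C@H](/C=C(/CO[Si](C)(C)C(C)(C)C)CCC=C)[C@@H]1[C@H](OC(=O)CC(C)C)CC(=C)C=O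
F10 | step 10 | (1R)-1-[(2R,3S)-2-[(1E)-2-{[(tert-butyldimethylsilyl)oxy]methyl}hexa-1,5-dien-1-yl]-4-methylidene-5-oxooxolan-3-yl]-3-(hydroxymethyl)but-3-en-1-yl 3-methylbutanoate | C=C1C(=O)O[C@H](/C=C(/CO[Si](C)(C)C(C)(C)C)CCC=C)[C@@H]1[C@H](OC(=O)CC(C)C)CC(=C)CO
F11 | step 10 | analogue of 23 with CH2OH in place of CHO at C14 and tert-butyldimethylsilyl ether at C15 | C=C1C(=O)O[C@@H]2/C=C(/CO[Si](C)(C)C(C)(C)C)CC/C=C(/CO)C[C@@H](OC(=O)CC(C)C)[C@H]12
F12 | step 10 | 15-O-tert-butyldimethylsilyl ether of 23 | C=C1C(=O)O[C@@H]2/C=C(/CO[Si](C)(C)C(C)(C)C)CC/C=C(/C=O)C[C@@H](OC(=O)CC(C)C)[C@H]12
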